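## Retrosynthetic overview

1. The target is the 7,7′-linked homodimer of one benzofuran-3(2H)-one (ring A = benzene ring, ring B = furanone ring). The two tertiary OH groups are unveiled last from silyl ketals, and the C7–C7′ bond is cut to a monomeric C6 phenol (oxidative phenol coupling; C7 is its only unsubstituted ring carbon).
2. The C2–O(H) bond leads back to a 2-methylbenzofuran-3(2H)-one, one oxidation level lower. Its 3-silyloxybenzofuran is oxidised under catalyst control (asymmetric Rubottom oxidation), which sets C2 and gives the locked silyl ketal directly.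
3. Key disconnection: ring B is opened at C3–C3a and O1–C7a in one operation, to an aryne (triple bond C3a≡C7a of ring A) and the alkoxide of methyl lactate. Forward, the alkoxide adds to C7a and the aryl anion at C3a closes ring B on the ester carbon.
4. Enabling feature: O1 and the C3 carbonyl sit on adjacent carbons of ring A (C7a and C3a), and C3a is flanked by the C4 methoxy group while C7a is flanked by C7–H. In the aryne this one methoxy group steers oxygen to C7a and the carbanion to C3a.
5. Ring order: ring A is bought (2,3-dimethoxyphenol) and converted into the ortho-silylaryl triflate, ring B is made in the key step, and the second half arises by dimerisation.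

Key step: step 5

Assumption: the target structure carries no descriptor for the 7,7′ axis, so the axis is treated as not configurationally defined; the two (R)-hemiketal carbons, which can epimerise by ring–chain tautomerism, are carried as silyl ketals and unveiled only in the last step.

## Route

Step 1
Reactants: 1 2,3-dimethoxyphenol
Product: 3 2,3-dimethoxybenzene-1,4-diol, via 2,3-dimethoxy-1,4-benzoquinone 2 (not isolated)
Conditions: (KSO3)2NO, KH2PO4, H2O/acetone, 0 °C→rt; then Na2S2O4, H2O/EtOAc, rt
Reagents that add atoms: potassium nitrosodisulfonate (Fremy's salt), [K+].[K+].[O-]S(=O)(=O)N([O])S(=O)(=O)[O-]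
Why: Teuber oxidation: the nitroxyl radical oxidises a phenol with a free para position to the para-quinone only, and dithionite reduction in the same work-up gives the symmetric hydroquinone, so that the later monoprotection cannot give regioisomers.

Step 2
Reactants: 3 2,3-dimethoxybenzene-1,4-diol
Product: 4 4-(benzyloxy)-2,3-dimethoxyphenol
Conditions: BnBr (0.9 equiv), K2CO3, acetone, rt, N2
Reagents that add atoms: benzyl bromide, BrCc1ccccc1
Why: Williamson ether synthesis with a deficit of benzyl bromide: the two hydroxyls are equivalent by symmetry, so a single monoether is formed and is separated from dibenzyl ether and recovered diol (recycled).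

Step 3
Reactants: 4 4-(benzyloxy)-2,3-dimethoxyphenol
Product: 5 4-(benzyloxy)-6-bromo-2,3-dimethoxyphenol
Conditions: NBS, i-Pr2NH (cat.), CH2Cl2, −78→0 °C
Reagents that add atoms: N-bromosuccinimide, O=C1CCC(=O)N1Br
Why: Amine-catalysed ortho-bromination of a phenol (electrophilic aromatic substitution through an N-bromoamine hydrogen-bonded to the OH): of the two free ring positions only the one ortho to the free hydroxyl is addressed, the other lying ortho to the less activating benzyl ether.

Step 4
Reactants: 5 4-(benzyloxy)-6-bromo-2,3-dimethoxyphenol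
Product: 8 4-(benzyloxy)-2,3-dimethoxy-6-(trimethylsilyl)phenyl trifluoromethanesulfonate, via aryl trimethylsilyl ether 6 (not isolated), via lithium 2-silylphenoxide 7 (not isolated)
Conditions: HMDS, THF, 65 °C, then evaporate; n-BuLi, THF, −78 °C; Tf2O, −78→0 °C
Reagents that add atoms: hexamethyldisilazane, C[Si](C)(C)N[Si](C)(C)C; trifluoromethanesulfonic anhydride, O=S(=O)(OS(=O)(=O)C(F)(F)F)C(F)(F)F
Why: Standard three-stage route to an ortho-silylaryl triflate: O-silylation, bromine–lithium exchange followed by 1,3 O→C silyl shift (retro-Brook rearrangement) and O-triflation of the lithium phenoxide; exchange at −78 °C is faster than deprotonation of the benzyl ether.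

Step 5
Reactants: 8 4-(benzyloxy)-2,3-dimethoxy-6-(trimethylsilyl)phenyl trifluoromethanesulfonate; 9 methyl 2-hydroxypropanoate (racemic methyl lactate)
Product: 13 6-(benzyloxy)-4,5-dimethoxy-2-methylbenzofuran-3(2H)-one (racemic), via potassium lactate alkoxide 10 (not isolated), via aryne 11 (not isolated), via aryl anion 12 (not isolated)
Conditions: 9, KH, THF, 0 °C; then 8, KF, 18-crown-6, THF, 0 °C→rt; 1 M HCl
Reagents that add atoms: none
Why: Proposed new method: fluoride-induced 1,2-elimination of 8 gives aryne 11, whose triple bond spans the ring carbons that become C7a and C3a; alkoxide 10 adds to the carbon remote from the flanking methoxy group (C7a), and the aryl anion 12 thus formed at C3a, five atoms from the ester carbon, attacks it intramolecularly and expels methoxide. The closest known reactions are the aryne annulations of salicylate esters to xanthones and of N-sulfonyl α-amino esters to indolin-3-ones, in which a heteroatom adds to the aryne and the aryl anion is captured by the ester; closing the five-membered oxygen ring with an aliphatic α-hydroxy ester alkoxide is the untested element. Ring B closes in a 5-exo-trig acyl substitution. The only new stereocentre, C2–H, is formed racemic and needs no control because it is enolisable and is planarised in step 6. Regioselectivity is required and is secured by the methoxy group beside the triple bond: its inductive withdrawal distorts the aryne so that the distal carbon is the electrophilic terminus and the developing negative charge sits next to oxygen (the pattern of 3-methoxybenzyne), while the hydrogen on the other side exerts no bias. Capture of the aryl anion by acyl transfer rather than by protonation is secured by using the preformed alkoxide (no O–H in the adduct) in an aprotic medium.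

Step 6
Reactants: 13 6-(benzyloxy)-4,5-dimethoxy-2-methylbenzofuran-3(2H)-one (racemic)
Product: 14 {[6-(benzyloxy)-4,5-dimethoxy-2-methylbenzofuran-3-yl]oxy}(tert-butyl)dimethylsilane
Conditions: TBSOTf, Et3N, CH2Cl2, 0 °C
Reagents that add atoms: tert-butyldimethylsilyl trifluoromethanesulfonate, CC(C)(C)[Si](C)(C)OS(=O)(=O)C(F)(F)F
Why: Silyl enol ether formation by soft enolisation: the ketone is O-silylated to the aromatic 3-silyloxybenzofuran, which removes the racemic C2–H centre and presents C2=C3 as an electron-rich, arene-conjugated cyclic enol ether.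

Step 7
Reactants: 14 {[6-(benzyloxy)-4,5-dimethoxy-2-methylbenzofuran-3-yl]oxy}(tert-butyl)dimethylsilane
Product: 16 (S)-6-(benzyloxy)-2-[(tert-butyldimethylsilyl)oxy]-4,5-dimethoxy-2-methylbenzofuran-3(2H)-one, via silyloxy epoxide 15 (not isolated)
Conditions: (S,S)-[N,N′-bis(3,5-di-tert-butylsalicylidene)-1,2-cyclohexanediaminato]manganese chloride (trivalent manganese, 5 mol%), PhIO, 4-phenylpyridine N-oxide, 4 Å MS, CH2Cl2, 0 °C
Reagents that add atoms: iodosylbenzene, O=Ic1ccccc1
Why: Catalytic asymmetric Rubottom oxidation (Jacobsen–Katsuki oxygen transfer from the oxo-manganese salen complex to a silyl enol ether): oxygen is delivered to one face of C2=C3 to give epoxide 15, which opens at C3 (cation stabilised by the silyloxy group and the electron-rich arene) and collapses by 1,4 O→O silyl shift to the silyl ketal without breaking the new C2–O bond; the (S,S) catalyst is chosen by analogy with indene, a cyclic arene-conjugated olefin of the same shape, for which it delivers oxygen to the face that here leads to the (2S) silyl ketal, which is the (2R) hemiketal after desilylation.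

Step 8
Reactants: 16 (S)-6-(benzyloxy)-2-[(tert-butyldimethylsilyl)oxy]-4,5-dimethoxy-2-methylbenzofuran-3(2H)-one
Product: 17 (S)-2-[(tert-butyldimethylsilyl)oxy]-6-hydroxy-4,5-dimethoxy-2-methylbenzofuran-3(2H)-one
Conditions: H2 (1 atm), 10% Pd/C, EtOAc, rt
Reagents that add atoms: none
Why: Hydrogenolysis of a benzyl aryl ether under neutral conditions; the silyl ketal, the hindered aryl ketone and the C2 configuration are not affected, and the freed OH is the one needed to direct the coupling.

Step 9
Reactants: 17 (S)-2-[(tert-butyldimethylsilyl)oxy]-6-hydroxy-4,5-dimethoxy-2-methylbenzofuran-3(2H)-one (two molecules)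
Product: 18 (2S,2′S)-2,2′-bis[(tert-butyldimethylsilyl)oxy]-6,6′-dihydroxy-4,4′,5,5′-tetramethoxy-2,2′-dimethyl-[7,7′-bibenzofuran]-3,3′(2H,2′H)-dione
Conditions: Na2S2O8, FeSO4·7H2O (cat.), acetone/H2O, rt
Reagents that add atoms: none
Why: Biomimetic oxidative phenol coupling under the iron/persulfate conditions that dimerise 4-acyl-2-methoxyphenols such as apocynin and vanillin: the phenoxyl radical of 17 has its only unsubstituted spin-bearing carbon at C7 (the para carbon C3a and the other ortho carbon C5 are substituted), so radical–radical coupling and tautomerisation should give the 7,7′-biaryl, while C2 is a locked silyl ketal and cannot epimerise.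

Step 10
Reactants: 18 (2S,2′S)-2,2′-bis[(tert-butyldimethylsilyl)oxy]-6,6′-dihydroxy-4,4′,5,5′-tetramethoxy-2,2′-dimethyl-[7,7′-bibenzofuran]-3,3′(2H,2′H)-dione
Product: 19 (2R,2′R)-2,2′,6,6′-tetrahydroxy-4,4′,5,5′-tetramethoxy-2,2′-dimethyl-[7,7′-bibenzofuran]-3,3′(2H,2′H)-dione (CNP0171547.1)
Conditions: HF·pyridine, pyridine, THF, 0 °C
Reagents that add atoms: none
Why: Fluoride-mediated desilylation under weakly acidic, buffered conditions cleaves only the Si–O bonds, so both hemiketal carbons keep their spatial arrangement (the descriptor changes from S to R only because O–Si outranks the ring oxygen whereas O–H does not), and the product is isolated without contact with base to avoid ring–chain epimerisation.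

## Compound list

1 | 2,3-dimethoxyphenol | COc1cccc(O)c1OC | starting material
2 | 2,3-dimethoxy-1,4-benzoquinone | COC1=C(OC)C(=O)C=CC1=O | intermediate
3 | 2,3-dimethoxybenzene-1,4-diol | COc1c(O)ccc(O)c1OC | intermediate
4 | 4-(benzyloxy)-2,3-dimethoxyphenol | COc1c(O)ccc(OCc2ccccc2)c1OC | intermediate
5 | 4-(benzyloxy)-6-bromo-2,3-dimethoxyphenol | COc1c(O)c(Br)cc(OCc2ccccc2)c1OC | intermediate
6 | [4-(benzyloxy)-6-bromo-2,3-dimethoxyphenoxy]trimethylsilane | COc1c(O[Si](C)(C)C)c(Br)cc(OCc2ccccc2)c1OC | intermediate
7 | lithium 4-(benzyloxy)-2,3-dimethoxy-6-(trimethylsilyl)phenoxide | [Li+].COc1c([O-])c([Si](C)(C)C)cc(OCc2ccccc2)c1OC | intermediate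
8 | 4-(benzyloxy)-2,3-dimethoxy-6-(trimethylsilyl)phenyl trifluoromethanesulfonate | COc1c(OS(=O)(=O)C(F)(F)F)c([Si](C)(C)C)cc(OCc2ccccc2)c1OC | intermediate
9 | methyl 2-hydroxypropanoate (racemic methyl lactate) | COC(=O)C(C)O | starting material
10 | potassium 1-methoxy-1-oxopropan-2-olate (potassium alkoxide of 9) | [K+].COC(=O)C(C)[O-] | intermediate
11 | 5-(benzyloxy)-3,4-dimethoxybenzyne (5-(benzyloxy)-3,4-dimethoxy-1,2-didehydrobenzene) | COC1=C(OC)C(OCc2ccccc2)=CC#C1 | intermediate
12 | methyl 2-[5-(benzyloxy)-3,4-dimethoxy-2-potassiophenoxy]propanoate (aryl anion) | [K+].COC(=O)C(C)Oc1cc(OCc2ccccc2)c(OC)c(OC)[c-]1 | intermediate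
13 | 6-(benzyloxy)-4,5-dimethoxy-2-methylbenzofuran-3(2H)-one (racemic) | COc1c(OCc2ccccc2)cc2c(c1OC)C(=O)C(C)O2 | intermediate
14 | {[6-(benzyloxy)-4,5-dimethoxy-2-methylbenzofuran-3-yl]oxy}(tert-butyl)dimethylsilane | COc1c(OCc2ccccc2)cc2oc(C)c(O[Si](C)(C)C(C)(C)C)c2c1OC | intermediate
15 | (2S,3R)-6-(benzyloxy)-3-[(tert-butyldimethylsilyl)oxy]-2,3-epoxy-4,5-dimethoxy-2-methyl-2,3-dihydrobenzofuran | COc1c(OCc2ccccc2)cc2c(c1OC)[C@]3(O[Si](C)(C)C(C)(C)C)O[C@]3(C)O2 | intermediate
16 | (S)-6-(benzyloxy)-2-[(tert-butyldimethylsilyl)oxy]-4,5-dimethoxy-2-methylbenzofuran-3(2H)-one | COc1c(OCc2ccccc2)cc2c(c1OC)C(=O)[C@](C)(O[Si](C)(C)C(C)(C)C)O2 | intermediate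
17 | (S)-2-[(tert-butyldimethylsilyl)oxy]-6-hydroxy-4,5-dimethoxy-2-methylbenzofuran-3(2H)-one | COc1c(O)cc2c(c1OC)C(=O)[C@](C)(O[Si](C)(C)C(C)(C)C)O2 | intermediate
18 | (2S,2′S)-2,2′-bis[(tert-butyldimethylsilyl)oxy]-6,6′-dihydroxy-4,4′,5,5′-tetramethoxy-2,2′-dimethyl-[7,7′-bibenzofuran]-3,3′(2H,2′H)-dione | COc1c(O)c(-c2c(O)c(OC)c(OC)c3c2O[C@@](C)(O[Si](C)(C)C(C)(C)C)C3=O)c2c(c1OC)C(=O)[C@](C)(O[Si](C)(C)C(C)(C)C)O2 | intermediate
19 | (2R,2′R)-2,2′,6,6′-tetrahydroxy-4,4′,5,5′-tetramethoxy-2,2′-dimethyl-[7,7′-bibenzofuran]-3,3′(2H,2′H)-dione | COc1c(O)c(-c2c(O)c(OC)c(OC)c3c2O[C@@](C)(O)C3=O)c2c(c1OC)C(=O)[C@](C)(O)O2 | target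

## Step count and risks

Total step count: 10. Longest linear sequence: 10 steps (1 → 19); 9 enters in step 5.

Steps most likely to fail:

1. Step 5 (proposed new method). The aryl anion may be protonated, or may take the α-hydrogen of the lactate unit, faster than it is acylated, so that O-arylation occurs without ring closure; self-condensation of the lactate alkoxide may also compete. Fallback with known chemistry, setting out from 8: the same aryne is generated with CsF in THF (sealed tube, heat) in the presence of 2-chloropropanoic acid. Aryne insertion into the C–O bond of the carboxylic acid follows: the carboxylate adds at the same distal carbon and an acyl shift through a four-membered transition state moves the acyl group to the neighbouring carbon. This gives 1-[4-(benzyloxy)-6-hydroxy-2,3-dimethoxyphenyl]-2-chloropropan-1-one F1. Ring B is then closed at O1–C2 instead, by intramolecular O-alkylation (K2CO3, KI cat., acetone), and the route is rejoined at 13.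

2. Step 7. Facial discrimination of the tetrasubstituted enol ether by the oxo-manganese salen complex may be insufficient, or the sense of induction may be opposite to the indene analogy. Fallback, setting out from 14: uncatalysed Rubottom oxidation (mCPBA, NaHCO3, CH2Cl2, 0 °C) gives racemic 6-(benzyloxy)-2-[(tert-butyldimethylsilyl)oxy]-4,5-dimethoxy-2-methylbenzofuran-3(2H)-one F2. The configurationally locked silyl ketal is resolved by preparative chromatography on a chiral stationary phase, and the (S) enantiomer rejoins the route at 16.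

3. Step 9. Coupling at the doubly flanked C7 may be slow, so that over-oxidation of the more electron-rich biphenol, C–O coupling or acid-induced loss of the silyl groups in the aqueous medium takes over. Fallback, setting out from 16 (benzyl ether retained), and using the fact that C7 is the only free ring position:
   - Iodination (NIS, TFA cat., MeCN) gives (S)-6-(benzyloxy)-2-[(tert-butyldimethylsilyl)oxy]-7-iodo-4,5-dimethoxy-2-methylbenzofuran-3(2H)-one F3.
   - Miyaura borylation of half of the material (B2pin2, Pd(dppf)Cl2, KOAc, dioxane, 80 °C) gives (S)-6-(benzyloxy)-2-[(tert-butyldimethylsilyl)oxy]-4,5-dimethoxy-2-methyl-7-(4,4,5,5-tetramethyl-1,3,2-dioxaborolan-2-yl)benzofuran-3(2H)-one F4.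
   - Suzuki–Miyaura coupling of F3 with F4 (Pd(OAc)2, SPhos, K3PO4, toluene/H2O, 90 °C) gives (2S,2′S)-6,6′-bis(benzyloxy)-2,2′-bis[(tert-butyldimethylsilyl)oxy]-4,4′,5,5′-tetramethoxy-2,2′-dimethyl-[7,7′-bibenzofuran]-3,3′(2H,2′H)-dione F5.
   - Hydrogenolysis (H2, 10% Pd/C, EtOAc) returns to the route at 18.

## Further compounds

F1 | step 5 | 1-[4-(benzyloxy)-6-hydroxy-2,3-dimethoxyphenyl]-2-chloropropan-1-one | COc1c(OCc2ccccc2)cc(O)c(C(=O)C(C)Cl)c1OC
F2 | step 7 | racemic 6-(benzyloxy)-2-[(tert-butyldimethylsilyl)oxy]-4,5-dimethoxy-2-methylbenzofuran-3(2H)-one | COc1c(OCc2ccccc2)cc2c(c1OC)C(=O)C(C)(O[Si](C)(C)C(C)(C)C)O2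
F3 | step 9 | (S)-6-(benzyloxy)-2-[(tert-butyldimethylsilyl)oxy]-7-iodo-4,5-dimethoxy-2-methylbenzofuran-3(2H)-one | COc1c(OCc2ccccc2)c(I)c2c(c1OC)C(=O)[C@](C)(O[Si](C)(C)C(C)(C)C)O2
F4 | step 9 | (S)-6-(benzyloxy)-2-[(tert-butyldimethylsilyl)oxy]-4,5-dimethoxy-2-methyl-7-(4,4,5,5-tetramethyl-1,3,2-dioxaborolan-2-yl)benzofuran-3(2H)-one | COc1c(OCc2ccccc2)c(B3OC(C)(C)C(C)(C)O3)c2c(c1OC)C(=O)[C@](C)(O[Si](C)(C)C(C)(C)C)O2
F5 | step 9 | (2S,2′S)-6,6′-bis(benzyloxy)-2,2′-bis[(tert-butyldimethylsilyl)oxy]-4,4′,5,5′-tetramethoxy-2,2′-dimethyl-[7,7′-bibenzofuran]-3,3′(2H,2′H)-dione | COc1c(OCc2ccccc2)c(-c2c(OCc3ccccc3)c(OC)c(OC)c3c2O[C@@](C)(O[Si](C)(C)C(C)(C)C)C3=O)c2c(c1OC)C(=O)[C@](C)(O[Si](C)(C)C(C)(C)C)O2
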